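**Retrosynthetic overview**

- Target 17 comes from lactone 16 (ring A as MOM ether, ring B as acetate) by one acidic methanolysis.
- 16 is cut into dienoic acid 9 and diazonium salt 15; the C6–aryl (ring B) bond and the C5–O1 bond are made together and close the butenolide, the only ring built (rings A and B are bought).
- 9 comes from dienoate 8, made by Suzuki vinylation of (E)-enol triflate 6, which comes from β-keto ester 5 (aldol of methyl methoxyacetate 2 with aldehyde 1, then oxidation).
- 15 comes from aniline 14, reached by Stille prenylation of 2-bromo-4-nitrophenyl acetate 11 and nitro reduction.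
- Feature: in the lactone (O1, C2=O, C3–OMe, C4–ring A, C5–H) the ring oxygen O1 sits on C5 and the ring-B aryl group on the neighbouring exocyclic CH2 (C6). This vicinal aryl/carboxylate-oxygen pair is what an aryl group and a carboxylate oxygen leave when they add across a terminal C5=C6 alkene.

Key step: step 10

Assumption: the sense of induction of the bis(oxazoline) ligand on this substrate class cannot be predicted with certainty; the route is written with the (S,S)-ligand, and the (R,R)-ligand would be used if that is the one that favours the (5R)-lactone.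

**Route**

Step 1
Reactants: 1 4-(methoxymethoxy)benzaldehyde; 2 methyl methoxyacetate
Product: 4 methyl 3-hydroxy-2-methoxy-3-[4-(methoxymethoxy)phenyl]propanoate (racemic syn/anti mixture), via lithium enolate of methyl methoxyacetate 3 (not isolated)
Conditions: LiN(i-Pr)2, THF, −78 °C; then 1, −78 °C; AcOH quench
Reagents that add atoms: none
Why: Directed aldol addition in which the preformed lithium ester enolate adds to the non-enolisable aldehyde at −78 °C faster than it self-condenses; both new stereocentres are removed in steps 2 and 3, so the mixture is used as such.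

Step 2
Reactants: 4 methyl 3-hydroxy-2-methoxy-3-[4-(methoxymethoxy)phenyl]propanoate
Product: 5 methyl 2-methoxy-3-[4-(methoxymethoxy)phenyl]-3-oxopropanoate
Conditions: Dess–Martin periodinane, CH2Cl2, 0 °C → rt
Reagents that add atoms: none
Why: Dess–Martin oxidation of a secondary benzylic alcohol to the aryl ketone under conditions that leave the MOM acetal and the ester untouched.

Step 3
Reactants: 5 methyl 2-methoxy-3-[4-(methoxymethoxy)phenyl]-3-oxopropanoate
Product: 6 methyl (2E)-2-methoxy-3-[4-(methoxymethoxy)phenyl]-3-{[(trifluoromethyl)sulfonyl]oxy}prop-2-enoate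
Conditions: Tf2O, aq. LiOH, toluene, 0–5 °C
Reagents that add atoms: trifluoromethanesulfonic anhydride, O=S(=O)(OS(=O)(=O)C(F)(F)F)C(F)(F)F
Why: Schotten–Baumann-type O-triflation of the β-keto ester enolate under lithium-chelate control: lithium bridges the enolate oxygen and the ester carbonyl, so the triflate should form cis to CO2Me, which is (E) because OMe outranks CO2Me.

Step 4
Reactants: 6 methyl (2E)-2-methoxy-3-[4-(methoxymethoxy)phenyl]-3-{[(trifluoromethyl)sulfonyl]oxy}prop-2-enoate; 7 vinylboronic acid pinacol ester
Product: 8 methyl (2Z)-2-methoxy-3-[4-(methoxymethoxy)phenyl]penta-2,4-dienoate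
Conditions: Pd(PPh3)4 (3 mol%), K3PO4, 1,4-dioxane/H2O, 50 °C
Reagents that add atoms: none
Why: Suzuki–Miyaura coupling of an activated β-carbonyl alkenyl triflate, which proceeds with retention of alkene geometry and so places the vinyl group cis to the ester.

Step 5
Reactants: 8 methyl (2Z)-2-methoxy-3-[4-(methoxymethoxy)phenyl]penta-2,4-dienoate
Product: 9 (2Z)-2-methoxy-3-[4-(methoxymethoxy)phenyl]penta-2,4-dienoic acid
Conditions: LiOH·H2O, THF/MeOH/H2O, rt; then cold 0.5 M HCl to pH 4 (EtOAc present)
Reagents that add atoms: lithium hydroxide, [Li+].[OH-]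
Why: Saponification of the methyl ester, to which the MOM ether and the diene are stable; the acid is set free only with cold dilute acid so that the protonated diene cannot lactonise.

Step 6
Reactants: 10 2-bromo-4-nitrophenol
Product: 11 2-bromo-4-nitrophenyl acetate
Conditions: Ac2O, pyridine, DMAP (cat.), CH2Cl2, 0 °C → rt
Reagents that add atoms: acetic anhydride, CC(=O)OC(C)=O
Why: DMAP-catalysed O-acetylation of an acidic phenol, which also removes the proton that would destroy the allylstannane in step 7.

Step 7
Reactants: 11 2-bromo-4-nitrophenyl acetate; 12 tributyl(3-methylbut-2-en-1-yl)stannane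
Product: 13 2-(3-methylbut-2-en-1-yl)-4-nitrophenyl acetate
Conditions: Pd(PPh3)4 (5 mol%), toluene, 100 °C
Reagents that add atoms: none
Why: Stille coupling of an electron-poor aryl bromide with a prenylstannane, in which reductive elimination from the π-prenyl palladium intermediate at its unsubstituted terminus gives the linear prenyl arene; the neutral, amine-free medium spares the activated aryl acetate.

Step 8
Reactants: 13 2-(3-methylbut-2-en-1-yl)-4-nitrophenyl acetate
Product: 14 4-amino-2-(3-methylbut-2-en-1-yl)phenyl acetate
Conditions: Zn dust, AcOH, EtOAc, 0 °C → rt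
Reagents that add atoms: none
Why: Dissolving-metal reduction of the nitro group to the aniline, which leaves the trisubstituted alkene (no hydrogenation catalyst) and the aryl acetate (acidic, non-nucleophilic medium) intact.

Step 9
Reactants: 14 4-amino-2-(3-methylbut-2-en-1-yl)phenyl acetate
Product: 15 4-acetoxy-3-(3-methylbut-2-en-1-yl)benzenediazonium tetrafluoroborate
Conditions: t-BuONO, HBF4·OEt2, MeCN, −10 → 0 °C; Et2O (precipitation)
Reagents that add atoms: tert-butyl nitrite, CC(C)(C)ON=O; tetrafluoroboric acid (diethyl ether complex), [H+].F[B-](F)(F)F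
Why: Non-aqueous diazotisation of the aniline with an alkyl nitrite and HBF4, in which N-nitrosation is much faster than attack on the prenyl alkene and the absence of water and alcohol solvent protects the now strongly activated aryl acetate.

Step 10
Reactants: 9 (2Z)-2-methoxy-3-[4-(methoxymethoxy)phenyl]penta-2,4-dienoic acid; 15 4-acetoxy-3-(3-methylbut-2-en-1-yl)benzenediazonium tetrafluoroborate
Product: 16 (5R)-5-[4-acetoxy-3-(3-methylbut-2-en-1-yl)benzyl]-3-methoxy-4-[4-(methoxymethoxy)phenyl]furan-2(5H)-one
Conditions: Cu(MeCN)4PF6 (10 mol%), (S,S)-2,2′-(propane-2,2-diyl)bis(4-tert-butyl-4,5-dihydrooxazole) (12 mol%), 2,6-di-tert-butylpyridine (1.2 equiv), 15 (1.5 equiv), EtOAc, 0 °C → rt, argon, dark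
Reagents that add atoms: none
Why: Proposed new method: monovalent copper bearing the bis(oxazoline) reduces 15 to the ring-B aryl radical with loss of N2, the radical adds to the unhindered terminal CH2 (C6) of 9, and the resulting radical, delocalised over C5 and C3, is captured at C5 by the divalent copper carboxylate as a six-membered trivalent copper metallacycle whose C–O reductive elimination forms the lactone and returns monovalent copper. The closest known reaction type is the copper/bis(oxazoline)-catalysed enantioselective radical oxyarylation of 4-aryl-4-pentenoic and 2-vinylbenzoic acids with arenediazonium salts, which has not been shown on a conjugated dienoic acid with an allylic radical relay. The butenolide closes in the 5-exo-trig sense on the C5=C6 alkene (O1–C5 bond formed, C6 exocyclic), which the (Z)-geometry of C3=C4 makes possible by holding the carboxylate next to C5, while closure at C3 would need a three-membered lactone. The C5 stereocentre is set in the copper-mediated C–O bond formation, in which the C2-symmetric tert-butyl bis(oxazoline) on the carboxylate-bound copper selects one face of the planar allyl radical. The step needs regioselective radical addition at C6, secured by the monosubstituted vinyl terminus next to a tetrasubstituted, captodatively deactivated C3=C4 alkene, and it needs radical capture to outrun diffusion of the radical away from copper, which the carboxylate tether favours. 2,6-Di-tert-butylpyridine takes up the HBF4 that the equation releases, so that the acid-labile diene, MOM ether and prenyl group are spared and no racemic acid-catalysed lactonisation competes.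

Step 11
Reactants: 16 (5R)-5-[4-acetoxy-3-(3-methylbut-2-en-1-yl)benzyl]-3-methoxy-4-[4-(methoxymethoxy)phenyl]furan-2(5H)-one
Product: 17 (5R)-5-[4-hydroxy-3-(3-methylbut-2-en-1-yl)benzyl]-4-(4-hydroxyphenyl)-3-methoxyfuran-2(5H)-one
Conditions: HCl (1.25 M in MeOH), 0 °C → rt
Reagents that add atoms: none
Why: Acid-catalysed transacetalisation of the aryl MOM ether and transesterification of the aryl acetate in anhydrous methanol should free both phenols in one operation; C5 epimerises only under base (through the 2-oxyfuran anion), and the enol ether can only exchange methanol for methanol.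

**Compound list**

1 | 4-(methoxymethoxy)benzaldehyde | COCOc1ccc(C=O)cc1 | starting material
2 | methyl methoxyacetate | COCC(=O)OC | starting material
3 | lithium enolate of methyl methoxyacetate | COC=C(OC)O[Li] | intermediate (not isolated)
4 | methyl 3-hydroxy-2-methoxy-3-[4-(methoxymethoxy)phenyl]propanoate (racemic syn/anti mixture) | COCOc1ccc(cc1)C(O)C(OC)C(=O)OC | intermediate
5 | methyl 2-methoxy-3-[4-(methoxymethoxy)phenyl]-3-oxopropanoate (racemic) | COCOc1ccc(cc1)C(=O)C(OC)C(=O)OC | intermediate
6 | methyl (2E)-2-methoxy-3-[4-(methoxymethoxy)phenyl]-3-{[(trifluoromethyl)sulfonyl]oxy}prop-2-enoate | COC(=O)/C(OC)=C(\OS(=O)(=O)C(F)(F)F)c1ccc(OCOC)cc1 | intermediate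
7 | vinylboronic acid pinacol ester | C=CB1OC(C)(C)C(C)(C)O1 | starting material
8 | methyl (2Z)-2-methoxy-3-[4-(methoxymethoxy)phenyl]penta-2,4-dienoate | C=C/C(c1ccc(OCOC)cc1)=C(/OC)C(=O)OC | intermediate
9 | (2Z)-2-methoxy-3-[4-(methoxymethoxy)phenyl]penta-2,4-dienoic acid | C=C/C(c1ccc(OCOC)cc1)=C(/OC)C(=O)O | intermediate
10 | 2-bromo-4-nitrophenol | Oc1ccc(cc1Br)[N+](=O)[O-] | starting material
11 | 2-bromo-4-nitrophenyl acetate | CC(=O)Oc1ccc(cc1Br)[N+](=O)[O-] | intermediate
12 | tributyl(3-methylbut-2-en-1-yl)stannane | CCCC[Sn](CCCC)(CCCC)CC=C(C)C | starting material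
13 | 2-(3-methylbut-2-en-1-yl)-4-nitrophenyl acetate | CC(=O)Oc1ccc(cc1CC=C(C)C)[N+](=O)[O-] | intermediate
14 | 4-amino-2-(3-methylbut-2-en-1-yl)phenyl acetate | CC(=O)Oc1ccc(N)cc1CC=C(C)C | intermediate
15 | 4-acetoxy-3-(3-methylbut-2-en-1-yl)benzenediazonium tetrafluoroborate | CC(=O)Oc1ccc([N+]#N)cc1CC=C(C)C.F[B-](F)(F)F | intermediate
16 | (5R)-5-[4-acetoxy-3-(3-methylbut-2-en-1-yl)benzyl]-3-methoxy-4-[4-(methoxymethoxy)phenyl]furan-2(5H)-one | COC1=C(c2ccc(OCOC)cc2)[C@@H](Cc2ccc(OC(C)=O)c(CC=C(C)C)c2)OC1=O | intermediate
17 | (5R)-5-[4-hydroxy-3-(3-methylbut-2-en-1-yl)benzyl]-4-(4-hydroxyphenyl)-3-methoxyfuran-2(5H)-one | COC1=C(c2ccc(O)cc2)[C@@H](Cc2ccc(O)c(CC=C(C)C)c2)OC1=O | target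

**Step count**

Total: 11 steps. Longest linear sequence: 7 steps (steps 1–5, 10 and 11).

**Steps most likely to fail**

1. Step 10. The C–O bond formation at a secondary allylic radical may show poor facial discrimination, or the radical may leave the copper centre and react by racemic cation or dimerisation pathways. The fallback closes the lactone by a Nozaki–Hiyama–Kishi coupling and sets out from enol triflate 6 and diazonium salt 15. Suzuki–Miyaura coupling of 15 with CH2=CHBF3K (Pd(OAc)2, 1,4-dioxane, rt) would give 4-ethenyl-2-(3-methylbut-2-en-1-yl)phenyl acetate F1. Aldehyde-selective Wacker oxidation of this styrene (PdCl2(MeCN)2, 1,4-benzoquinone, t-BuOH/H2O, 85 °C) would give 2-(3-methylbut-2-en-1-yl)-4-(2-oxoethyl)phenyl acetate F2. Coupling of 6 with F2 mediated by CrCl2 and catalytic NiCl2 in the presence of a chiral sulfonamide ligand on chromium would give a chromium alkoxide that lactonises onto the cis methyl ester, and the route is rejoined at 16; any remaining (5S)-enantiomer would be removed by preparative chiral HPLC.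

2. Step 3. Chelate control of the enolate geometry may be incomplete during O-triflation, so that the triflate is installed trans to the ester. The fallback fixes the geometry in a ring and sets out from methyl methoxyacetate 2. C-Acetylation of its enolate 3 with N-acetylimidazole (THF, −78 °C) would give methyl 2-methoxy-3-oxobutanoate F3. Its dianion (NaH, then n-BuLi, THF) would be hydroxymethylated at the terminal methyl group with gaseous formaldehyde to give methyl 5-hydroxy-2-methoxy-3-oxopentanoate F4. This lactonises on treatment with dilute aqueous NaOH and acidification to 3-methoxyoxane-2,4-dione F5. Tf2O and i-Pr2NEt in CH2Cl2 at −78 °C would give 3-methoxy-2-oxo-5,6-dihydro-2H-pyran-4-yl trifluoromethanesulfonate F6. Suzuki–Miyaura coupling with 4-(methoxymethoxy)phenylboronic acid (Pd(PPh3)4, K3PO4, 1,4-dioxane/H2O) would give 3-methoxy-4-[4-(methoxymethoxy)phenyl]-5,6-dihydro-2H-pyran-2-one F7. LiN(SiMe3)2 in THF (−78 → 0 °C) would remove a C5 proton and expel the carboxylate from C6 (E1cB ring opening), which leaves the vinyl group and the carboxyl group cis; the route is rejoined at acid 9, bypassing 6 and 8.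

3. Step 11. During the acidic methanolysis HCl or methanol may add to the prenyl double bond, or the alkene may cyclise onto the freed ortho-phenol to a 2,2-dimethylchroman. The fallback removes the two groups one after the other without Brønsted acid and sets out from 16. TMSOTf and 2,2′-bipyridyl in CH2Cl2 at 0 °C would convert the aryl MOM ether into (5R)-5-[4-acetoxy-3-(3-methylbut-2-en-1-yl)benzyl]-3-methoxy-4-[4-(trimethylsilyloxy)phenyl]furan-2(5H)-one F8 while ring B is still acetylated, so no free ortho-phenol is present. Aqueous work-up would hydrolyse the silyl ether to (5R)-5-[4-acetoxy-3-(3-methylbut-2-en-1-yl)benzyl]-4-(4-hydroxyphenyl)-3-methoxyfuran-2(5H)-one F9. Hydrazine acetate in DMF (0 °C → rt) would then cleave the aryl acetate near neutrality, and the route is rejoined at 17.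

**Further compounds**

F1 | step 10 | 4-ethenyl-2-(3-methylbut-2-en-1-yl)phenyl acetate | CC(=O)Oc1ccc(C=C)cc1CC=C(C)C
F2 | step 10 | 2-(3-methylbut-2-en-1-yl)-4-(2-oxoethyl)phenyl acetate | CC(=O)Oc1ccc(CC=O)cc1CC=C(C)C
F3 | step 3 | methyl 2-methoxy-3-oxobutanoate | CC(=O)C(OC)C(=O)OC
F4 | step 3 | methyl 5-hydroxy-2-methoxy-3-oxopentanoate | OCCC(=O)C(OC)C(=O)OC
F5 | step 3 | 3-methoxyoxane-2,4-dione | COC1C(=O)CCOC1=O
F6 | step 3 | 3-methoxy-2-oxo-5,6-dihydro-2H-pyran-4-yl trifluoromethanesulfonate | COC1=C(OS(=O)(=O)C(F)(F)F)CCOC1=O
F7 | step 3 | 3-methoxy-4-[4-(methoxymethoxy)phenyl]-5,6-dihydro-2H-pyran-2-one | COC1=C(c2ccc(OCOC)cc2)CCOC1=O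
F8 | step 11 | (5R)-5-[4-acetoxy-3-(3-methylbut-2-en-1-yl)benzyl]-3-methoxy-4-[4-(trimethylsilyloxy)phenyl]furan-2(5H)-one | COC1=C(c2ccc(O[Si](C)(C)C)cc2)[C@@H](Cc2ccc(OC(C)=O)c(CC=C(C)C)c2)OC1=O
F9 | step 11 | (5R)-5-[4-acetoxy-3-(3-methylbut-2-en-1-yl)benzyl]-4-(4-hydroxyphenyl)-3-methoxyfuran-2(5H)-one | COC1=C(c2ccc(O)cc2)[C@@H](Cc2ccc(OC(C)=O)c(CC=C(C)C)c2)OC1=O
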